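**Assumption (one line):** the SMILES is taken literally (4R,5S,6S,8S,10R, with the 4,5‑epoxide cis on the ring); ring atoms carry germacrane numbers (C1 ketone, C4/C5 epoxide, C6 lactone O‑carbon, C7=C11, C8 ester carbon, C10 methyl carbon, C12 lactone C=O, C13 CH2OAc); C11, which is destroyed in step 12, is carried as an unassigned mixture and left undefined in the SMILES.

**Retrosynthetic overview**
1. Target ⇐ late C8 esterification with inversion (Mitsunobu), C7=C11 by dehydration of a C11 carbinol, C8–OH from a C8–Si bond (Tamao), C1 ketone from the C1=C10 alkene (hydroboration/oxidation).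
2. γ‑Lactone ⇐ aldol of the C6/C7 enolate with ethyl acetoxypyruvate (brings C11–C13), then reduction of the epoxy ketone and lactonisation.
3. Ten‑membered ring ⇐ anionic oxy‑Cope [3,3] of a 1‑alkenyl‑2‑isopropenyl‑epoxycyclohexanol: forms C8–C9, sets C8, releases the C6/C7 enolate.
4. Cope substrate ⇐ (R)‑isopiperitenone (from (S)‑limonene) + (E)‑silylvinyl nucleophile, then OH‑directed epoxidation (sets C4/C5).
5. Ring order: cyclohexene (bought) → oxirane → cyclodecene → γ‑lactone → butenolide.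

**Route**

Step 1
Reactants: 1 (S)-(−)-limonene
Product: 2 (R)-(−)-isopiperitenone [(6R)-3-methyl-6-(prop-1-en-2-yl)cyclohex-2-en-1-one]
Conditions: t‑BuOOH, Cr(CO)6 (cat.), MeCN, reflux; chromatography (carvone removed)
Reagents that add atoms: tert‑butyl hydroperoxide CC(C)(C)OO
Why: Chromium‑catalysed allylic oxidation of the ring CH2 between the alkene and the stereocentre gives the enone without touching the bought stereocentre (S→R is only a CIP priority change).

Step 2
Reactants: 3 (E)-1,2-bis(tributylstannyl)ethene; 4 benzylchlorodimethylsilane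
Product: 6 (E)-benzyldimethyl[2-(tributylstannyl)ethenyl]silane, via (E)-2-(tributylstannyl)ethenyllithium 5 (not isolated)
Conditions: n‑BuLi (1.0 equiv), THF, −78 °C; then 4, −78 → 0 °C
Reagents that add atoms: none
Why: Mono tin–lithium exchange followed by silylation of the vinyllithium proceeds with retention of the E geometry.

Step 3
Reactants: 2 (R)-isopiperitenone; 6 (E)-benzyldimethyl[2-(tributylstannyl)ethenyl]silane
Product: 9 (1R,6R)-1-[(E)-2-(benzyldimethylsilyl)ethenyl]-3-methyl-6-(prop-1-en-2-yl)cyclohex-2-en-1-ol (OH cis to isopropenyl), via (E)-2-(benzyldimethylsilyl)ethenyllithium 7 (not isolated), via alkenylcerium dichloride 8 (not isolated)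
Conditions: 6, n‑BuLi, THF, −78 → −40 °C; anhydrous CeCl3, −78 °C; then 2, −78 °C; H2O work‑up; minor C1 epimer removed by chromatography
Reagents that add atoms: none
Why: Organocerium 1,2‑addition (no enolisation of the racemisable α′‑centre) occurs on the carbonyl face anti to the neighbouring isopropenyl group, as hydride does with this enone, so OH ends cis and the two alkenyl groups trans.

Step 4
Reactants: 9 dienol from step 3
Product: 10 (1S,2R,3R,6R)-2-[(E)-2-(benzyldimethylsilyl)ethenyl]-6-methyl-3-(prop-1-en-2-yl)-7-oxabicyclo[4.1.0]heptan-2-ol (epoxide O, OH and isopropenyl all cis)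
Conditions: VO(acac)2 (5 mol %), t‑BuOOH (1.1 equiv), CH2Cl2, 0 °C
Reagents that add atoms: tert‑butyl hydroperoxide CC(C)(C)OO
Why: Vanadium‑catalysed hydroxyl‑directed epoxidation hits the most nucleophilic (ring, trisubstituted, allylic) alkene and delivers oxygen syn to the tertiary OH, fixing C4/C5 as 4R,5S.

Step 5
Reactants: 11 ethyl bromopyruvate
Product: 12 ethyl 3-acetoxy-2-oxopropanoate
Conditions: KOAc, DMF, 0 °C → rt
Reagents that add atoms: potassium acetate CC(=O)[O-].[K+]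
Why: SN2 displacement of the activated α‑bromo ketone by acetate.

Step 6
Reactants: 10 epoxy alcohol; 12 ethyl 3-acetoxy-2-oxopropanoate
Product: 16 ethyl 3-acetoxy-2-[(7R,8R)-8-(benzyldimethylsilyl)-4,5-epoxy-6-oxogermacr-1(10)E-en-7-yl]-2-(trimethylsilyloxy)propanoate, via potassium alkoxide 13 (not isolated), via ten-membered potassium enolate 14 (not isolated), via potassium aldolate 15 (not isolated)
Conditions: KH, 18‑crown‑6, THF, 0 → 25 °C; cool to −78 °C, 12 (1.5 equiv); then TMSCl, −78 → 0 °C; pH 7 work‑up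
Reagents that add atoms: chlorotrimethylsilane C[Si](C)(C)Cl
Why: Anionic oxy‑Cope [3,3] rearrangement through a chair transition state with both alkenyl groups equatorial forms C8–C9 and the ten‑membered ring, transfers the carbinol chirality to C8 (E‑silyl equatorial → 8R) and gives the (E)‑C1=C10 alkene and a regiodefined C6/C7 enolate, which adds (aldol) to the keto group of 12 from the outer ring face before O‑silylation.

Step 7
Reactants: 16 silylated aldol
Product: 17 13-acetoxy-8-(benzyldimethylsilyl)-4,5-epoxy-11-(trimethylsilyloxy)germacr-1(10)E-en-12,6-olide (6S; 8R; cis-fused lactone)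
Conditions: Zn(BH4)2, Et2O, −20 → 0 °C; H2O work‑up
Reagents that add atoms: none
Why: Zinc borohydride reduces the chelated α,β‑epoxy ketone from the outer ring face (erythro to the epoxide C–O), setting 6S, and the zinc alkoxide closes the γ‑lactone on the ethyl ester.

Step 8
Reactants: 17 lactone
Product: 20 13-acetoxy-8-(benzyldimethylsilyl)-4,5-epoxy-1-oxo-11-(trimethylsilyloxy)germacran-12,6-olide (6S; 8R; 10R), via C1 alkylborane 18 (not isolated), via C1 alcohol 19 (not isolated)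
Conditions: BH3·THF (1.2 equiv), THF, 0 °C; then NMO (6 equiv), TPAP (10 mol %), 4 Å MS, CH2Cl2, rt
Reagents that add atoms: N‑methylmorpholine N‑oxide C[N+]1([O-])CCOCC1
Why: Hydroboration of the (E)‑trisubstituted C1=C10 alkene from its exposed outer face puts boron on C1 and hydrogen on C10 (10R), and the amine‑oxide/TPAP oxidation takes the borane through the alcohol to the C1 ketone in one pot.

Step 9
Reactants: 20 silyl ketone
Product: 22 13-acetoxy-4,5-epoxy-8,11-dihydroxy-1-oxogermacran-12,6-olide (6S; 8R; 10R), via C8 fluorosilane 21 (not isolated)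
Conditions: TBAF (2.2 equiv), THF, 0 °C; then KHCO3, 30 % H2O2, MeOH/THF, rt
Reagents that add atoms: hydrogen peroxide OO
Why: Tamao–Fleming oxidation: fluoride cleaves the benzyl–silicon bond (and the TMS ether) and peroxide oxidises the C8–Si bond with retention, giving the (8R)‑alcohol.

Step 10
Reactants: 23 2-(hydroxymethyl)acrylic acid
Product: 25 2-[(tert-butyldimethylsilyloxy)methyl]acrylic acid, via bis-silylated acid 24 (not isolated)
Conditions: TBSCl (2.2 equiv), imidazole, DMF, rt; then AcOH/THF/H2O, rt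
Reagents that add atoms: tert‑butyldimethylsilyl chloride CC(C)(C)[Si](C)(C)Cl
Why: Bis‑silylation followed by selective hydrolysis of the labile silyl ester leaves the primary TBS ether.

Step 11
Reactants: 22 diol; 25 protected acid
Product: 26 13-acetoxy-8-{2-[(tert-butyldimethylsilyloxy)methyl]acryloyloxy}-4,5-epoxy-11-hydroxy-1-oxogermacran-12,6-olide (6S; 8S; 10R)
Conditions: PPh3, DIAD, toluene/THF, 0 °C → rt
Reagents that add atoms: none
Why: Mitsunobu esterification is an SN2 displacement with inversion, turning the (8R)‑alcohol into the required (8S)‑ester while the tertiary C11–OH stays inert.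

Step 12
Reactants: 26 hydroxy lactone
Product: 27 (4R,5S,6S,8S,10R)-13-acetoxy-8-{2-[(tert-butyldimethylsilyloxy)methyl]acryloyloxy}-4,5-epoxy-1-oxogermacr-7(11)-en-12,6-olide
Conditions: Martin sulfurane (1.5 equiv), CH2Cl2, 0 °C → rt
Reagents that add atoms: none
Why: Martin sulfurane dehydration of the tertiary α‑hydroxy lactone should give the more substituted, lactone‑conjugated C7=C11 alkene (Saytzeff), erasing the temporary C7 and C11 stereocentres.

Step 13
Reactants: 27 silyl ether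
Product: 28 target (CNP0258719.1)
Conditions: HF·pyridine, pyridine/THF, 0 °C
Reagents that add atoms: none
Why: Buffered fluoride desilylation frees the primary allylic alcohol without affecting the acetate, epoxide, ketone or the two unsaturated esters.

**Compound list**
1 | (S)-(−)-limonene | C=C(C)[C@H]1CCC(C)=CC1 | starting material
2 | (R)-(−)-isopiperitenone | C=C(C)[C@H]1CCC(C)=CC1=O | intermediate
3 | (E)-1,2-bis(tributylstannyl)ethene | CCCC[Sn](CCCC)(CCCC)/C=C/[Sn](CCCC)(CCCC)CCCC | starting material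
4 | benzylchlorodimethylsilane | C[Si](C)(Cl)Cc1ccccc1 | starting material
5 | (E)-2-(tributylstannyl)ethenyllithium | [Li]/C=C/[Sn](CCCC)(CCCC)CCCC | intermediate
6 | (E)-benzyldimethyl[2-(tributylstannyl)ethenyl]silane | CCCC[Sn](CCCC)(CCCC)/C=C/[Si](C)(C)Cc1ccccc1 | intermediate
7 | (E)-2-(benzyldimethylsilyl)ethenyllithium | [Li]/C=C/[Si](C)(C)Cc1ccccc1 | intermediate
8 | dichloro[(E)-2-(benzyldimethylsilyl)ethenyl]cerium | Cl[Ce](Cl)/C=C/[Si](C)(C)Cc1ccccc1 | intermediate
9 | (1R,6R)-1-[(E)-2-(benzyldimethylsilyl)ethenyl]-3-methyl-6-(prop-1-en-2-yl)cyclohex-2-en-1-ol | C=C(C)[C@H]1CCC(C)=C[C@]1(O)/C=C/[Si](C)(C)Cc1ccccc1 | intermediate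
10 | (1S,2R,3R,6R)-2-[(E)-2-(benzyldimethylsilyl)ethenyl]-6-methyl-3-(prop-1-en-2-yl)-7-oxabicyclo[4.1.0]heptan-2-ol | C=C(C)[C@H]1CC[C@@]2(C)O[C@H]2[C@]1(O)/C=C/[Si](C)(C)Cc1ccccc1 | intermediate
11 | ethyl bromopyruvate | CCOC(=O)C(=O)CBr | starting material
12 | ethyl 3-acetoxy-2-oxopropanoate | CCOC(=O)C(=O)COC(C)=O | intermediate
13 | potassium alkoxide of 10 | [K+].C=C(C)[C@H]1CC[C@@]2(C)O[C@H]2[C@]1([O-])/C=C/[Si](C)(C)Cc1ccccc1 | intermediate
14 | potassium (8R)-8-(benzyldimethylsilyl)-4,5-epoxygermacra-1(10)E,6Z-dien-6-olate | [K+].[O-]/C1=C\[C@@H](C/C(C)=C/CC[C@@]2(C)O[C@@H]12)[Si](C)(C)Cc1ccccc1 | intermediate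
15 | potassium aldolate (C11 alkoxide of 16 without TMS) | [K+].C(c1ccccc1)[Si](C)(C)[C@@H]1C/C(C)=C/CC[C@@]2(C)O[C@H]2C(=O)[C@H]1C([O-])(COC(C)=O)C(=O)OCC | intermediate
16 | ethyl 3-acetoxy-2-[(7R,8R)-8-(benzyldimethylsilyl)-4,5-epoxy-6-oxogermacr-1(10)E-en-7-yl]-2-(trimethylsilyloxy)propanoate | C(c1ccccc1)[Si](C)(C)[C@@H]1C/C(C)=C/CC[C@@]2(C)O[C@H]2C(=O)[C@H]1C(O[Si](C)(C)C)(COC(C)=O)C(=O)OCC | intermediate
17 | 13-acetoxy-8-(benzyldimethylsilyl)-4,5-epoxy-11-(trimethylsilyloxy)germacr-1(10)E-en-12,6-olide (6S,8R) | C(c1ccccc1)[Si](C)(C)[C@@H]1C/C(C)=C/CC[C@@]2(C)O[C@H]2[C@H]3OC(=O)C(O[Si](C)(C)C)(COC(C)=O)[C@@H]13 | intermediate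
18 | C1 alkylborane from 17 | C(c1ccccc1)[Si](C)(C)[C@@H]1C[C@@H](C)[C@@H](B)CC[C@@]2(C)O[C@H]2[C@H]3OC(=O)C(O[Si](C)(C)C)(COC(C)=O)[C@@H]13 | intermediate
19 | C1 alcohol from 18 | C(c1ccccc1)[Si](C)(C)[C@@H]1C[C@@H](C)[C@@H](O)CC[C@@]2(C)O[C@H]2[C@H]3OC(=O)C(O[Si](C)(C)C)(COC(C)=O)[C@@H]13 | intermediate
20 | 13-acetoxy-8-(benzyldimethylsilyl)-4,5-epoxy-1-oxo-11-(trimethylsilyloxy)germacran-12,6-olide (6S,8R,10R) | C(c1ccccc1)[Si](C)(C)[C@@H]1C[C@@H](C)C(=O)CC[C@@]2(C)O[C@H]2[C@H]3OC(=O)C(O[Si](C)(C)C)(COC(C)=O)[C@@H]13 | intermediate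
21 | 13-acetoxy-4,5-epoxy-8-(fluorodimethylsilyl)-11-hydroxy-1-oxogermacran-12,6-olide | F[Si](C)(C)[C@@H]1C[C@@H](C)C(=O)CC[C@@]2(C)O[C@H]2[C@H]3OC(=O)C(O)(COC(C)=O)[C@@H]13 | intermediate
22 | 13-acetoxy-4,5-epoxy-8,11-dihydroxy-1-oxogermacran-12,6-olide (6S,8R,10R) | O[C@@H]1C[C@@H](C)C(=O)CC[C@@]2(C)O[C@H]2[C@H]3OC(=O)C(O)(COC(C)=O)[C@@H]13 | intermediate
23 | 2-(hydroxymethyl)acrylic acid | C=C(CO)C(=O)O | starting material
24 | tert-butyldimethylsilyl 2-[(tert-butyldimethylsilyloxy)methyl]acrylate | C=C(CO[Si](C)(C)C(C)(C)C)C(=O)O[Si](C)(C)C(C)(C)C | intermediate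
25 | 2-[(tert-butyldimethylsilyloxy)methyl]acrylic acid | C=C(CO[Si](C)(C)C(C)(C)C)C(=O)O | intermediate
26 | 13-acetoxy-8-{2-[(tert-butyldimethylsilyloxy)methyl]acryloyloxy}-4,5-epoxy-11-hydroxy-1-oxogermacran-12,6-olide (6S,8S,10R) | C=C(CO[Si](C)(C)C(C)(C)C)C(=O)O[C@H]1C[C@@H](C)C(=O)CC[C@@]2(C)O[C@H]2[C@H]3OC(=O)C(O)(COC(C)=O)[C@@H]13 | intermediate
27 | TBS ether of the target | C=C(CO[Si](C)(C)C(C)(C)C)C(=O)O[C@H]1C[C@@H](C)C(=O)CC[C@@]2(C)O[C@H]2[C@H]2OC(=O)C(COC(C)=O)=C12 | intermediate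
28 | CNP0258719.1 | C=C(CO)C(=O)O[C@H]1C[C@@H](C)C(=O)CC[C@@]2(C)O[C@H]2[C@H]2OC(=O)C(COC(C)=O)=C12 | target

**Totals:** 13 steps; longest linear sequence 10 steps (1, 3, 4, 6, 7, 8, 9, 11, 12, 13).

**Three steps most likely to fail**

Step 6. The crown‑complexed potassium enolate may deprotonate the enolisable keto ester 12 (or attack its acetate) instead of adding to it. The fallback sets out from 10 and comes back at 17. The same oxy‑Cope is run, but enolate 14 is alkylated with ethyl bromoacetate, a robust electrophile, giving the γ‑keto ester F1. Zn(BH4)2 reduction with lactonisation gives the lactone F2. KHMDS and racemic 2‑(phenylsulfonyl)‑3‑phenyloxaziridine hydroxylate C11 to the α‑hydroxy lactone F3. Its dianion (LDA, 2.2 equiv) is hydroxymethylated with gaseous formaldehyde to the diol F4. Ac2O/pyridine acetylates only the primary alcohol to the hydroxy acetate F5, and TMSCl/imidazole then gives 17.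

Step 9. The fluoride/bicarbonate Tamao conditions act on a substrate carrying an acetate, an epimerisable α‑methyl ketone (also a γ,δ‑epoxy ketone) and a lactone next to the new C8–OH, so acetate loss, C10 epimerisation or translactonisation may compete. The fallback sets out from 17 and comes back at 22. The C–Si bond is oxidised before the ketone exists (TBAF; then H2O2/KHCO3) to the alkene diol F6. TESCl/imidazole protects only the secondary C8–OH to give the triethylsilyl ether F7. Hydroboration with NMO/TPAP oxidation as in step 8 gives the keto silyl ether F8, and PPTS/MeOH removes the TES group to give 22.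

Step 12. The dehydration may go towards C13 (exocyclic enol acetate) or stall if no C7–H is suitably placed. The fallback sets out from 22 and comes back at 27. Dess–Martin oxidation of the C8 alcohol gives the 1,8‑diketone F9, in which H7 is now α to a ketone. MsCl/Et3N then eliminates the C11 hydroxyl by E1cB with unambiguous regiochemistry to the 8‑oxo butenolide F10. Luche reduction (NaBH4, CeCl3, −78 °C) of the conjugated C8 ketone from the outer face gives the allylic alcohol F11 (8R expected; an 8S epimer would be esterified with DCC/DMAP instead). Mitsunobu esterification with 25 returns to 27.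

**Further compounds**
F1 | step 6 | ethyl 2-[(7R,8R)-8-(benzyldimethylsilyl)-4,5-epoxy-6-oxogermacr-1(10)E-en-7-yl]acetate | C(c1ccccc1)[Si](C)(C)[C@@H]1C/C(C)=C/CC[C@@]2(C)O[C@H]2C(=O)[C@H]1CC(=O)OCC
F2 | step 6 | 13-nor-8-(benzyldimethylsilyl)-4,5-epoxygermacr-1(10)E-en-12,6-olide | C(c1ccccc1)[Si](C)(C)[C@@H]1C/C(C)=C/CC[C@@]2(C)O[C@H]2[C@H]3OC(=O)C[C@@H]13
F3 | step 6 | 13-nor-8-(benzyldimethylsilyl)-4,5-epoxy-11-hydroxygermacr-1(10)E-en-12,6-olide | C(c1ccccc1)[Si](C)(C)[C@@H]1C/C(C)=C/CC[C@@]2(C)O[C@H]2[C@H]3OC(=O)C(O)[C@@H]13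
F4 | step 6 | 8-(benzyldimethylsilyl)-4,5-epoxy-11,13-dihydroxygermacr-1(10)E-en-12,6-olide | C(c1ccccc1)[Si](C)(C)[C@@H]1C/C(C)=C/CC[C@@]2(C)O[C@H]2[C@H]3OC(=O)C(O)(CO)[C@@H]13
F5 | step 6 | 13-acetoxy-8-(benzyldimethylsilyl)-4,5-epoxy-11-hydroxygermacr-1(10)E-en-12,6-olide | C(c1ccccc1)[Si](C)(C)[C@@H]1C/C(C)=C/CC[C@@]2(C)O[C@H]2[C@H]3OC(=O)C(O)(COC(C)=O)[C@@H]13
F6 | step 9 | 13-acetoxy-4,5-epoxy-8,11-dihydroxygermacr-1(10)E-en-12,6-olide (8R) | O[C@@H]1C/C(C)=C/CC[C@@]2(C)O[C@H]2[C@H]3OC(=O)C(O)(COC(C)=O)[C@@H]13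
F7 | step 9 | 13-acetoxy-4,5-epoxy-11-hydroxy-8-(triethylsilyloxy)germacr-1(10)E-en-12,6-olide | CC[Si](CC)(CC)O[C@@H]1C/C(C)=C/CC[C@@]2(C)O[C@H]2[C@H]3OC(=O)C(O)(COC(C)=O)[C@@H]13
F8 | step 9 | 13-acetoxy-4,5-epoxy-11-hydroxy-1-oxo-8-(triethylsilyloxy)germacran-12,6-olide | CC[Si](CC)(CC)O[C@@H]1C[C@@H](C)C(=O)CC[C@@]2(C)O[C@H]2[C@H]3OC(=O)C(O)(COC(C)=O)[C@@H]13
F9 | step 12 | 13-acetoxy-4,5-epoxy-11-hydroxy-1,8-dioxogermacran-12,6-olide | O=C1C[C@@H](C)C(=O)CC[C@@]2(C)O[C@H]2[C@H]3OC(=O)C(O)(COC(C)=O)[C@@H]13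
F10 | step 12 | 13-acetoxy-4,5-epoxy-1,8-dioxogermacr-7(11)-en-12,6-olide | O=C1C[C@@H](C)C(=O)CC[C@@]2(C)O[C@H]2[C@H]2OC(=O)C(COC(C)=O)=C12
F11 | step 12 | (8R)-13-acetoxy-4,5-epoxy-8-hydroxy-1-oxogermacr-7(11)-en-12,6-olide | O[C@@H]1C[C@@H](C)C(=O)CC[C@@]2(C)O[C@H]2[C@H]2OC(=O)C(COC(C)=O)=C12
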